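At early times the thing to watch on this bench is where one molecule of partner will end, so this note for whoever takes over starts there.

| flask | starting material | second substrate | partner | free catalyst | time | remark |
|---|---|---|---|---|---|---|
| spring | 0.20 M (fed, over 12.0 s) | 0.500 equiv | 0.800 equiv | 1.3 mol% | 15 s | all but starting material at the start; starting material goes in evenly over 12.0 s, the run ends at 15 s |
| autumn | 0.20 M | 0.500 equiv | 0.800 equiv | 1.3 mol% |  | one stirred flow tank at steady state, fed with the mixture as stated, mean residence time 15 s |
| midnight | 0.20 M | 0.500 equiv | 0.800 equiv | 1.3 mol% | 15 s | everything together in a closed stirred flask, run for 15 s |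
| dusk | 0.20 M | 0.500 equiv | 0.800 equiv | 1.3 mol% |  | one stirred flow tank at steady state, fed with the mixture as stated, mean residence time 45.0 s |

    starting material + free catalyst ⇌ catalyst intermediate A (K1 = 210 L mol⁻¹, k1 = 140 L mol⁻¹ s⁻¹)
    partner + catalyst intermediate A → free catalyst + target (k2 = 17 L mol⁻¹ s⁻¹)
    second substrate + free catalyst ⇌ catalyst intermediate B (K3 = 17 L mol⁻¹, k3 = 16 L mol⁻¹ s⁻¹)
    partner + catalyst intermediate B → free catalyst + second product (k4 = 17 L mol⁻¹ s⁻¹)
    partner → decomposed reagent (k5 = 0.016 s⁻¹)

- the stated concentrations are those of everything mixed, before any reaction; amounts are the same in each set-up
- the feed brings no volume worth counting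
- run time (spring): 15 s

- the set-up with the highest amount of target at the outlet or at the end, in percent of the starting material put in ("none" if the first two lie within 2 percentage points) (spring / autumn / midnight / dusk / none)
- amount of target at the outlet or at the end, in percent of the starting material put in, spring
- amount of target at the outlet or at the end, in percent of the starting material put in, autumn
- amount of target at the outlet or at the end, in percent of the starting material put in, midnight
- amount of target at the outlet or at the end, in percent of the starting material put in, dusk

In midnight, starting material catches free catalyst at 28.0 s⁻¹, while partner releases catalyst from catalyst intermediate A at 2.72 s⁻¹. Capture is the faster, so catalyst waits mainly as catalyst intermediate A, the resting state. Partner, the limiting reagent at 0.800 equiv, meets either bound form with the same constant. A molecule of partner therefore has two exits: bound catalyst at 0.0442 s⁻¹ or decay at 0.016 s⁻¹.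

catalyst share = 0.0442 s⁻¹ / (0.0442 s⁻¹ + 0.016 s⁻¹) = 73.4%

This catalyst share is the chance that partner ends on bound catalyst and not in decay. The freed catalyst then forks between starting material and second substrate, taken at their charge:

target share = 140 L mol⁻¹ s⁻¹ / (140 L mol⁻¹ s⁻¹ + 16 L mol⁻¹ s⁻¹ × 0.500 equiv) = 94.6%

target limit = catalyst share × target share × 0.800 equiv = 55.6%

Partner is spent at 0.0602 s⁻¹, which scales that limit:

midnight: limit × (1 − e^(−rate × time)) = 33.0%

autumn: limit × rate × τ / (1 + rate × τ) = 26.4%

dusk: the same with 45.0 s = 40.6%

These figures count free catalyst as bound, so they lean high. Spring gets no figure, because its starting material arrives over 12.0 s and the target share above does not hold at its early times. Of the three reckoned figures, dusk's is the highest.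

The forecast reads 24.7% for spring, 24.6% for autumn, 30.5% for midnight and 38.3% for dusk, with dusk best. Its ground: “yield is set by how much time the partner survives, given its decay and its consumption”. Its midnight figure stands 2.5 percentage points below the reckoning.

The simulation gives 24.7% for spring, 24.6% for autumn, 30.6% for midnight and 38.5% for dusk, with dusk best.

Midnight has not come to rest at 15 s: after 150 s its target stands at 53.7%, a further 23 points. That midnight value lies 1.9 points below the reckoned target limit of 55.6%, and the reckoned partner remaining in midnight at that time is 0.0120% of its charge. Spring grows by a larger factor than midnight, to about twice its 24.7%: after 150 s its target stands at 49.8%, which is 5.8 points below the same reckoned limit.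

(The rate constants were drawn at random within sensible limits; the flask was simulated.)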